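**Retrosynthetic overview**
1. The target is reached by allylic oxidation of an isopropenyl precursor (SeO2, then MnO2). That precursor comes from one nickel-catalysed, enantioconvergent, reductive three-component coupling of a 5-iodo-2,3-dihydrobenzofuran, acetaldehyde and isovaleryl chloride, which forms the C-5–C-1′ bond, brings in the C-1′ isovalerate and sets C-1′ (R) by catalyst control.
2. Enabling feature: the side-chain carbon C-1′ carries a methyl group and an acyloxy oxygen, so it is the carbonyl carbon of acetaldehyde in O-acylated form; its chloride gives an oxygen-stabilised radical whose ester carbonyl can chelate nickel. C-5 of the benzene ring (ring A) lies para to the ring oxygen O-1, the position already iodinated in commercial 5-iodosalicylaldehyde.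
3. The aryl iodide comes from a trans diol by C-3 acylation and dehydration of the side-chain tertiary carbinol. The dihydrofuran ring (ring B) comes from a threo epoxy alcohol by 5-exo-tet phenoxide opening with inversion at C-2.
4. The epoxy alcohol comes from an (R)-allylic alcohol by hydroxyl-directed epoxidation, and the allylic alcohol from silylated 5-iodosalicylaldehyde by catalytic asymmetric alkenylzinc addition. C-3 is set by catalysis and C-2 is relayed from it.
5. Ring order: ring A is bought; ring B is the only ring formed (step 4).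

Key step: step 7

Remark: the sense of induction of (+)-MIB (step 2) and of the bis(oxazoline) antipode (step 7) is assumed by analogy with simple aryl substrates and would be fixed on a model, the other antipode being used if needed; atom numbers follow the benzofuran skeleton, C-1′ being the side-chain carbon on C-5.

**Route**

Step 1
Reactants: 1 2-hydroxy-5-iodobenzaldehyde
Product: 2 2-[(tert-butyldimethylsilyl)oxy]-5-iodobenzaldehyde
Conditions: TBSCl, imidazole, CH2Cl2, 0 °C to rt
Reagents that add atoms: tert-butyldimethylsilyl chloride, CC(C)(C)[Si](C)(C)Cl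
Why: Imidazole-mediated silylation of the phenol masks the acidic OH, which would otherwise quench the organozinc reagent and disturb the chiral catalyst of step 2; no stereocentre is formed.

Step 2
Reactants: 2 2-[(tert-butyldimethylsilyl)oxy]-5-iodobenzaldehyde, 3 1-bromo-2-methylprop-1-ene
Product: 6 (1R)-1-{2-[(tert-butyldimethylsilyl)oxy]-5-iodophenyl}-3-methylbut-2-en-1-ol, via (2-methylprop-1-enyl)lithium 4 (not isolated), via bis(2-methylprop-1-enyl)zinc 5 (not isolated)
Conditions: 3 (2.4 equiv), t-BuLi (4.8 equiv), Et2O, −78 °C; ZnBr2 (1.2 equiv), −78 to 0 °C; N,N,N′,N′-tetraethylethylenediamine, toluene; (+)-MIB (10 mol %), 2, 0 °C; then H2O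
Reagents that add atoms: 1-bromo-2-methylprop-1-ene (3), CC(C)=CBr
Why: Catalytic enantioselective alkenylzinc 1,2-addition to an aryl aldehyde (amino-alcohol catalysis; the zinc reagent comes from lithium–bromine exchange and transmetalation, and the diamine masks LiBr to suppress the racemic background) should set C-3 as R through face selection by the MIB–zinc complex, while the aryl iodide stays inert because all t-BuLi is consumed before 2 is added.

Step 3
Reactants: 6 (1R)-1-{2-[(tert-butyldimethylsilyl)oxy]-5-iodophenyl}-3-methylbut-2-en-1-ol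
Product: 7 (S)-{2-[(tert-butyldimethylsilyl)oxy]-5-iodophenyl}[(2R)-3,3-dimethyloxiran-2-yl]methanol (threo)
Conditions: mCPBA, NaHCO3, CH2Cl2, 0 °C
Reagents that add atoms: mCPBA, O=C(OO)c1cccc(Cl)c1
Why: In this hydroxyl-directed Prilezhaev epoxidation, 1,3-allylic strain with the alkene methyl cis to the carbinol holds C-3–H in the alkene plane, so the hydrogen-bonded peracid should deliver oxygen syn to OH and give the threo epoxy alcohol, the new epoxide CH centre (R) being set by substrate control from C-3.

Step 4
Reactants: 7 (S)-{2-[(tert-butyldimethylsilyl)oxy]-5-iodophenyl}[(2R)-3,3-dimethyloxiran-2-yl]methanol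
Product: 9 (2S,3S)-2-(2-hydroxypropan-2-yl)-5-iodo-2,3-dihydro-1-benzofuran-3-ol (trans), via potassium phenoxide of the epoxy alcohol 8 (not isolated)
Conditions: K2CO3 (0.3 equiv), MeOH, rt to 40 °C
Reagents that add atoms: none
Why: Base-catalysed methanolysis of the aryl silyl ether frees the phenoxide, which should open the epoxide in a 5-exo-tet SN2 reaction at the secondary carbon (attack at the tertiary carbon is disfavoured under basic conditions), closing ring B with inversion at C-2 and so turning the threo epoxide into the 2,3-trans diol.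

Step 5
Reactants: 9 (2S,3S)-2-(2-hydroxypropan-2-yl)-5-iodo-2,3-dihydro-1-benzofuran-3-ol, 10 3-methylbutanoyl chloride (isovaleryl chloride)
Product: 11 (2S,3S)-2-(2-hydroxypropan-2-yl)-5-iodo-2,3-dihydro-1-benzofuran-3-yl 3-methylbutanoate
Conditions: pyridine, DMAP (cat.), CH2Cl2, 0 °C
Reagents that add atoms: 3-methylbutanoyl chloride (10), CC(C)CC(Cl)=O
Why: DMAP-catalysed acylation with the acid chloride should esterify only the secondary benzylic C-3 hydroxyl, the tertiary carbinol being too hindered at 0 °C; no stereocentre is touched.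

Step 6
Reactants: 11 (2S,3S)-2-(2-hydroxypropan-2-yl)-5-iodo-2,3-dihydro-1-benzofuran-3-yl 3-methylbutanoate
Product: 12 (2R,3S)-5-iodo-2-(prop-1-en-2-yl)-2,3-dihydro-1-benzofuran-3-yl 3-methylbutanoate
Conditions: Burgess reagent, toluene, 50 °C
Reagents that add atoms: none
Why: Burgess dehydration (syn Ei elimination through the sulfamate ester) should take a hydrogen from one of the two methyl groups and not the hindered C-2–H, in line with the general preference of syn eliminations to run away from an ether oxygen, and its neutral conditions spare the ionisable benzylic C-3 ester (the C-2 descriptor changes from S to R by priority only).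

Step 7
Reactants: 12 (2R,3S)-5-iodo-2-(prop-1-en-2-yl)-2,3-dihydro-1-benzofuran-3-yl 3-methylbutanoate, 13 acetaldehyde, 10 3-methylbutanoyl chloride
Product: 15 (2R,3S)-5-[(1R)-1-(3-methylbutanoyloxy)ethyl]-2-(prop-1-en-2-yl)-2,3-dihydro-1-benzofuran-3-yl 3-methylbutanoate, via 1-chloroethyl 3-methylbutanoate 14 (not isolated)
Conditions: 13 (1.5 equiv), 10 (1.3 equiv), ZnCl2 (2 mol %), neat, −10 °C to rt, N2 purge; then added slowly to 12, NiBr2(dme) (10 mol %), chiral 4,4′-di(heptan-4-yl)-2,2′-bi(2-oxazoline) (12 mol %, antipode giving the R centre), Mn powder (3 equiv), NaI (0.25 equiv), DMA, 0 to 10 °C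
Reagents that add atoms: acetaldehyde (13), CC=O; 3-methylbutanoyl chloride (10), CC(C)CC(Cl)=O
Why: Proposed new method: ZnCl2-catalysed addition of 10 to 13 gives racemic 14; zerovalent nickel inserts into the C-5–I bond of 12, a monovalent nickel species abstracts chlorine from 14 to give the planar, oxygen-stabilised 1-(acyloxy)ethyl radical, the aryl nickel complex captures it, and reductive elimination from trivalent nickel forms the C-5–C-1′ bond while Mn returns nickel to the zerovalent state. The closest known reaction types are the nickel-catalysed enantioconvergent coupling of racemic 1-haloalkyl esters (made in the flask from an aldehyde and an acyl halide) with organozinc reagents and the nickel-catalysed asymmetric reductive cross-electrophile arylation of racemic α-chloro esters and nitriles with aryl iodides; pairing an aryl iodide with a 1-chloroalkyl ester in a reductive three-component format is the untested part. No ring is closed. The new centre C-1′ should be set R by the twofold-symmetric bis(oxazoline) on nickel (catalyst control: both enantiomers of 14 converge on the same radical, and chelation of the ester carbonyl to nickel should rigidify the enantio-determining step), the C-2 and C-3 centres being too remote to interfere. The step needs cross-coupling to beat homocoupling, hydrodeiodination and β-hydride loss to a vinyl ester, and needs the C-5–I bond to react in preference to the allylic aryl ether C-2–O-1 and the benzylic C-3 ester; in the substrate the C-5–I bond is the only carbon–halogen bond and the allylic ether has a hindered 1,1-disubstituted alkene and a poor aryloxide leaving group, so fast oxidative addition of the aryl iodide at or below room temperature, the matched pairing of an sp2 iodide with an activated sp3 chloride and slow addition of 14 should secure this.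

Step 8
Reactants: 15 (2R,3S)-5-[(1R)-1-(3-methylbutanoyloxy)ethyl]-2-(prop-1-en-2-yl)-2,3-dihydro-1-benzofuran-3-yl 3-methylbutanoate
Product: 16 (2R,3S)-2-(3-hydroxyprop-1-en-2-yl)-5-[(1R)-1-(3-methylbutanoyloxy)ethyl]-2,3-dihydro-1-benzofuran-3-yl 3-methylbutanoate
Conditions: SeO2 (0.5 equiv), t-BuOOH (3 equiv), CH2Cl2, rt
Reagents that add atoms: tert-butyl hydroperoxide, CC(C)(C)OO (terminal oxygen source; the oxygen is transferred through selenium dioxide, O=[Se]=O)
Why: Selenium dioxide allylic oxidation (ene reaction, then [2,3]-sigmatropic shift) of the 1,1-disubstituted alkene should hydroxylate the methyl group in preference to the methine C-2–H, which is hindered and deactivated by two oxygen-bearing neighbours, and any enal formed by further oxidation is simply the product of step 9.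

Step 9
Reactants: 16 (2R,3S)-2-(3-hydroxyprop-1-en-2-yl)-5-[(1R)-1-(3-methylbutanoyloxy)ethyl]-2,3-dihydro-1-benzofuran-3-yl 3-methylbutanoate
Product: 17 (2R,3S)-5-[(1R)-1-(3-methylbutanoyloxy)ethyl]-2-(3-oxoprop-1-en-2-yl)-2,3-dihydro-1-benzofuran-3-yl 3-methylbutanoate (CNP0316116.2)
Conditions: MnO2 (activated, excess), CH2Cl2, rt
Reagents that add atoms: none
Why: MnO2 oxidation is selective for the primary allylic alcohol and runs under neutral heterogeneous conditions, so both esters and all three stereocentres should survive.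

**Compound list**
1 | 2-hydroxy-5-iodobenzaldehyde | O=Cc1cc(I)ccc1O | starting material
2 | 2-[(tert-butyldimethylsilyl)oxy]-5-iodobenzaldehyde | O=Cc1cc(I)ccc1O[Si](C)(C)C(C)(C)C | intermediate
3 | 1-bromo-2-methylprop-1-ene | CC(C)=CBr | starting material
4 | (2-methylprop-1-enyl)lithium | [Li]C=C(C)C | intermediate
5 | bis(2-methylprop-1-enyl)zinc | CC(C)=C[Zn]C=C(C)C | intermediate
6 | (1R)-1-{2-[(tert-butyldimethylsilyl)oxy]-5-iodophenyl}-3-methylbut-2-en-1-ol | O[C@@H](c1cc(I)ccc1O[Si](C)(C)C(C)(C)C)C=C(C)C | intermediate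
7 | (S)-{2-[(tert-butyldimethylsilyl)oxy]-5-iodophenyl}[(2R)-3,3-dimethyloxiran-2-yl]methanol | O[C@@H](c1cc(I)ccc1O[Si](C)(C)C(C)(C)C)[C@H]1OC1(C)C | intermediate
8 | potassium 2-{(S)-[(2R)-3,3-dimethyloxiran-2-yl](hydroxy)methyl}-4-iodophenoxide | O[C@@H](c1cc(I)ccc1[O-])[C@H]1OC1(C)C.[K+] | intermediate
9 | (2S,3S)-2-(2-hydroxypropan-2-yl)-5-iodo-2,3-dihydro-1-benzofuran-3-ol | CC(C)(O)[C@H]1Oc2ccc(I)cc2[C@@H]1O | intermediate
10 | 3-methylbutanoyl chloride | CC(C)CC(Cl)=O | starting material
11 | (2S,3S)-2-(2-hydroxypropan-2-yl)-5-iodo-2,3-dihydro-1-benzofuran-3-yl 3-methylbutanoate | CC(C)(O)[C@H]1Oc2ccc(I)cc2[C@@H]1OC(=O)CC(C)C | intermediate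
12 | (2R,3S)-5-iodo-2-(prop-1-en-2-yl)-2,3-dihydro-1-benzofuran-3-yl 3-methylbutanoate | C=C(C)[C@H]1Oc2ccc(I)cc2[C@@H]1OC(=O)CC(C)C | intermediate
13 | acetaldehyde | CC=O | starting material
14 | 1-chloroethyl 3-methylbutanoate (racemic) | CC(Cl)OC(=O)CC(C)C | intermediate
15 | (2R,3S)-5-[(1R)-1-(3-methylbutanoyloxy)ethyl]-2-(prop-1-en-2-yl)-2,3-dihydro-1-benzofuran-3-yl 3-methylbutanoate | C=C(C)[C@H]1Oc2ccc([C@@H](C)OC(=O)CC(C)C)cc2[C@@H]1OC(=O)CC(C)C | intermediate
16 | (2R,3S)-2-(3-hydroxyprop-1-en-2-yl)-5-[(1R)-1-(3-methylbutanoyloxy)ethyl]-2,3-dihydro-1-benzofuran-3-yl 3-methylbutanoate | C=C(CO)[C@H]1Oc2ccc([C@@H](C)OC(=O)CC(C)C)cc2[C@@H]1OC(=O)CC(C)C | intermediate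
17 | (2R,3S)-5-[(1R)-1-(3-methylbutanoyloxy)ethyl]-2-(3-oxoprop-1-en-2-yl)-2,3-dihydro-1-benzofuran-3-yl 3-methylbutanoate | C=C(C=O)[C@H]1Oc2ccc([C@@H](C)OC(=O)CC(C)C)cc2[C@@H]1OC(=O)CC(C)C | target

**Step count and risks**
Total steps: 9. Longest linear sequence: 9 steps, from 1; the coupling partner 14 is made in the flask of step 7.

Three steps most likely to fail:

1. Step 7 (proposed three-component coupling). The aryl iodide may be reduced or homocoupled, the chloro ester may lose hydride to a vinyl ester, or enantiocontrol at C-1′ may be poor. The fallback uses known chemistry and sets out from 12. Stille coupling with tributyl(1-ethoxyvinyl)stannane (PdCl2(PPh3)2, CuI, DMF, 50 °C) should give (2R,3S)-5-(1-ethoxyethenyl)-2-(prop-1-en-2-yl)-2,3-dihydro-1-benzofuran-3-yl 3-methylbutanoate F1. Brief hydrolysis (1 M HCl, THF, 0 °C) should give the methyl ketone (2R,3S)-5-acetyl-2-(prop-1-en-2-yl)-2,3-dihydro-1-benzofuran-3-yl 3-methylbutanoate F2. Noyori-type asymmetric transfer hydrogenation (RuCl(p-cymene)[(R,R)-TsDPEN], HCO2H/Et3N) should give (2R,3S)-5-[(1R)-1-hydroxyethyl]-2-(prop-1-en-2-yl)-2,3-dihydro-1-benzofuran-3-yl 3-methylbutanoate F3. Acylation with 10 (pyridine, DMAP, CH2Cl2, 0 °C) comes back to the route at 15.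

2. Step 6 (dehydration). Elimination may run toward C-2 (enol ether, then loss of the C-3 ester and aromatisation to a benzofuran), or O-1 may participate and expand the ring to a chromane. The fallback makes the isopropenyl group before ring B is closed and sets out from 7.
   - Acylation with 10 (pyridine, DMAP) should give (S)-{2-[(tert-butyldimethylsilyl)oxy]-5-iodophenyl}[(2R)-3,3-dimethyloxiran-2-yl]methyl 3-methylbutanoate F4.
   - Epoxide-to-allylic-ether isomerisation (TMSOTf, 2,6-lutidine, then DBU, CH2Cl2, −78 °C to rt) should give (1S,2S)-1-{2-[(tert-butyldimethylsilyl)oxy]-5-iodophenyl}-3-methyl-2-[(trimethylsilyl)oxy]but-3-en-1-yl 3-methylbutanoate F5. The C-2–O bond is untouched, so the threo relationship is kept.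
   - Citric acid in MeOH should remove the trimethylsilyl group and give (1S,2S)-1-{2-[(tert-butyldimethylsilyl)oxy]-5-iodophenyl}-2-hydroxy-3-methylbut-3-en-1-yl 3-methylbutanoate F6.
   - Mesylation (MsCl, Et3N, CH2Cl2, 0 °C) should give (1S,2S)-1-{2-[(tert-butyldimethylsilyl)oxy]-5-iodophenyl}-2-[(methanesulfonyl)oxy]-3-methylbut-3-en-1-yl 3-methylbutanoate F7.
   - TBAF (THF, 0 °C) then frees the phenoxide, which should displace the mesylate in a 5-exo-tet SN2 reaction with inversion at C-2 and come back to the route at 12.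

3. Step 8 (allylic oxidation). Oxidation of the isopropenyl methyl may be sluggish or unselective, and the selenium acids may ionise the two benzylic esters. The fallback sets out from 15. Ene-type allylic chlorination (N-chlorosuccinimide, PhSeCl (10 mol %), CH2Cl2, rt) should give (2R,3S)-2-(3-chloroprop-1-en-2-yl)-5-[(1R)-1-(3-methylbutanoyloxy)ethyl]-2,3-dihydro-1-benzofuran-3-yl 3-methylbutanoate F8. Amine N-oxide oxidation of the allylic chloride (Me3NO, DMSO, rt; Kornblum-type) comes back to the route directly at 17, bypassing 16 and step 9.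

**Further compounds**
F1 | step 7 | (2R,3S)-5-(1-ethoxyethenyl)-2-(prop-1-en-2-yl)-2,3-dihydro-1-benzofuran-3-yl 3-methylbutanoate | C=C(C)[C@H]1Oc2ccc(C(=C)OCC)cc2[C@@H]1OC(=O)CC(C)C
F2 | step 7 | (2R,3S)-5-acetyl-2-(prop-1-en-2-yl)-2,3-dihydro-1-benzofuran-3-yl 3-methylbutanoate | C=C(C)[C@H]1Oc2ccc(C(C)=O)cc2[C@@H]1OC(=O)CC(C)C
F3 | step 7 | (2R,3S)-5-[(1R)-1-hydroxyethyl]-2-(prop-1-en-2-yl)-2,3-dihydro-1-benzofuran-3-yl 3-methylbutanoate | C=C(C)[C@H]1Oc2ccc([C@@H](C)O)cc2[C@@H]1OC(=O)CC(C)C
F4 | step 6 | (S)-{2-[(tert-butyldimethylsilyl)oxy]-5-iodophenyl}[(2R)-3,3-dimethyloxiran-2-yl]methyl 3-methylbutanoate | CC(C)CC(=O)O[C@@H](c1cc(I)ccc1O[Si](C)(C)C(C)(C)C)[C@H]1OC1(C)C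
F5 | step 6 | (1S,2S)-1-{2-[(tert-butyldimethylsilyl)oxy]-5-iodophenyl}-3-methyl-2-[(trimethylsilyl)oxy]but-3-en-1-yl 3-methylbutanoate | CC(C)CC(=O)O[C@@H](c1cc(I)ccc1O[Si](C)(C)C(C)(C)C)[C@@H](O[Si](C)(C)C)C(C)=C
F6 | step 6 | (1S,2S)-1-{2-[(tert-butyldimethylsilyl)oxy]-5-iodophenyl}-2-hydroxy-3-methylbut-3-en-1-yl 3-methylbutanoate | CC(C)CC(=O)O[C@@H](c1cc(I)ccc1O[Si](C)(C)C(C)(C)C)[C@@H](O)C(C)=C
F7 | step 6 | (1S,2S)-1-{2-[(tert-butyldimethylsilyl)oxy]-5-iodophenyl}-2-[(methanesulfonyl)oxy]-3-methylbut-3-en-1-yl 3-methylbutanoate | CC(C)CC(=O)O[C@@H](c1cc(I)ccc1O[Si](C)(C)C(C)(C)C)[C@@H](OS(C)(=O)=O)C(C)=C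
F8 | step 8 | (2R,3S)-2-(3-chloroprop-1-en-2-yl)-5-[(1R)-1-(3-methylbutanoyloxy)ethyl]-2,3-dihydro-1-benzofuran-3-yl 3-methylbutanoate | C=C(CCl)[C@H]1Oc2ccc([C@@H](C)OC(=O)CC(C)C)cc2[C@@H]1OC(=O)CC(C)C
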